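A direct plan would make the C-(1,1-dimethylallyl)trihydroxyacetophenone A1 by a para-blocked Claisen rearrangement, condense it with the bis-silyl ether A2 of 3,4-dihydroxybenzaldehyde to the 2',4',6'-trihydroxychalcone A3, close ring C by an enantioselective intramolecular oxa-Michael addition to the silylated flavanone A4, and desilylate.
Its weakest steps would be:
- The ring closure that sets C2 is a reversible C–O bond formation on an unactivated, unprotected chalcone. No established asymmetric method covers it, and the base that closes the ring also reopens it, so C2 would be set under conditions that erase it.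
- The same closure would have to choose between the two ortho-phenols of A3. The 6- versus 8-position of the tert-alkyl group would then rest on a hydrogen-bond bias, not on connectivity.
- The aldol condensation of triply deprotonated A1, and the isolation of open A3, are fragile. 2',6'-Dihydroxychalcones cyclise spontaneously on acid work-up or silica to racemic flavanone, which would bypass the asymmetric step.

**Retrosynthetic overview**
- Target 14 comes from acid unmasking of 13. The key disconnection is the C2–C1' bond: a rhodium-catalysed enantioselective 1,4-addition of boronic acid 12 (ring B) to chromone 7 (rings A and C complete) joins the halves and creates C2 in an irreversible C–C bond formation.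
- Chromone 7 comes from an aromatic Claisen [3,3] shift of the O5-prenyl ether 4. The quaternary carbon on C6 is delivered from O5, whose only free ortho carbon is C6 (C4a is the ring fusion), so 6- versus 8-substitution is fixed by connectivity; anhydride trapping blocks the onward shift to C8.
- Ring order: ring C is present from the start in 5,7-dihydroxychromone 1 (O1 already fixed) and ring B is attached last. There is no chalcone, no phenol competition at ring closure, and no base after C2 is set.

Key step: step 5

Assumption: 5,7-dihydroxychromen-4-one is taken as a catalogue compound; the (S)-ligand is assigned to the (2S)-product by analogy with the facial preference of (S)-biaryl bisphosphines on cyclic enones, to be confirmed on the first run (the (R)-ligand would be used if the sense is opposite).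

**Step 1**
Reactants: 1 5,7-dihydroxychromen-4-one; 2 1-bromo-3-methylbut-2-ene (prenyl bromide)
Product: 4 7-(methoxymethoxy)-5-[(3-methylbut-2-en-1-yl)oxy]chromen-4-one, via 7-O-MOM chromone 3 (not isolated)
Conditions: K2CO3 (3 equiv), DMF, 0 °C; MOMCl (1.05 equiv), 0 °C → rt, 2 h; then 2 (1.5 equiv), 50 °C, 8 h
Reagents that add atoms: chloromethyl methyl ether, COCCl
Why: Two Williamson etherifications in one pot, ordered by acidity: the 7-OH (vinylogous acid, not hydrogen-bonded) is alkylated by the chloromethyl ether in the cold, the chelated 5-OH only on warming with prenyl bromide, and the polar aprotic medium favours O- over C-alkylation, so the allyl group is placed on O5.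

**Step 2**
Reactants: 4 7-(methoxymethoxy)-5-[(3-methylbut-2-en-1-yl)oxy]chromen-4-one
Product: 7 7-(methoxymethoxy)-6-(2-methylbut-3-en-2-yl)-4-oxochromen-5-yl acetate, via Claisen dienone 5 (not isolated), via free 5-phenol 6 (not isolated)
Conditions: Ac2O (5 equiv), PhNEt2, Ar, 160 °C, 3 h; cold aqueous citric acid wash
Reagents that add atoms: acetic anhydride, CC(=O)OC(C)=O
Why: Aromatic Claisen rearrangement, a [3,3] shift that inverts the allyl unit (O5–CH2CH=CMe2 to C6–CMe2CH=CH2) and can reach only C6 because the other ortho carbon C4a is the ring fusion; the amine enolises dienone 5 and the anhydride caps phenol 6 as it forms, the classical device that keeps an o-(1,1-dimethylallyl)phenol from moving on to the para position (here C8) by a Cope shift and from cyclising, and the acetate also masks the chelating 5-OH for step 5, all before any stereocentre exists.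

**Step 3**
Reactants: 8 4-bromobenzene-1,2-diol (4-bromocatechol)
Product: 9 4-bromo-1,2-bis(methoxymethoxy)benzene
Conditions: MOMCl (2.5 equiv), i-Pr2NEt (3 equiv), CH2Cl2, 0 °C → rt, 6 h
Reagents that add atoms: chloromethyl methyl ether, COCCl
Why: Amine-promoted Williamson-type acetal formation on both catechol oxygens; methoxymethyl ethers withstand butyllithium and the aqueous rhodium step and fall in the final acid step together with the ring A groups.

**Step 4**
Reactants: 9 4-bromo-1,2-bis(methoxymethoxy)benzene
Product: 12 [3,4-bis(methoxymethoxy)phenyl]boronic acid, via aryllithium 10 (not isolated), via lithium aryl(triisopropoxy)borate 11 (not isolated)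
Conditions: n-BuLi (1.05 equiv), THF, −78 °C, 15 min; B(Oi-Pr)3 (1.5 equiv), −78 °C → rt; sat. aq. NH4Cl
Reagents that add atoms: triisopropyl borate, CC(C)OB(OC(C)C)OC(C)C; water, O
Why: Bromine–lithium exchange is much faster at −78 °C than ortho-lithiation next to the acetal oxygens, and borate trapping followed by hydrolysis at pH 5–6 should give the boronic acid with both acetals intact.

**Step 5**
Reactants: 7 7-(methoxymethoxy)-6-(2-methylbut-3-en-2-yl)-4-oxochromen-5-yl acetate; 12 [3,4-bis(methoxymethoxy)phenyl]boronic acid
Product: 13 (2S)-2-[3,4-bis(methoxymethoxy)phenyl]-7-(methoxymethoxy)-6-(2-methylbut-3-en-2-yl)-4-oxo-2,3-dihydrochromen-5-yl acetate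
Conditions: [Rh(OH)(C8H12)]2 (C8H12 = 1,5-cyclooctadiene; 2.5 mol%), (S)-6,6'-dimethoxy-2,2'-bis[bis(3,4,5-trifluorophenyl)phosphino]-1,1'-biphenyl (5.5 mol%), 12 (2.5 equiv), toluene/H2O 10:1, 25 °C, 12–24 h
Reagents that add atoms: none
Why: Hayashi–Miyaura asymmetric 1,4-addition, the closest known reaction being the rhodium/bisphosphine-catalysed addition of arylboronic acids to chromones to give flavanones: boron-to-rhodium transmetalation gives an aryl complex of monovalent rhodium, the chromone C2=C3 bond inserts into the Rh–aryl bond with the aryl group going to C2, and water protonates the resulting rhodium oxa-π-allyl enolate and returns Rh–OH. No ring is closed; the step forms the C2–C1' bond that joins ring B to the finished A/C bicycle and creates the only stereocentre in an irreversible C–C bond formation. C2 is controlled by the C2-symmetric (S)-biaryl bisphosphine, whose quadrant pattern should let the flat benzopyranone bind through one enantioface only, so that the aryl group is delivered to the Re face of C2 and gives (2S). The step needs 1,4- over 1,2-addition and no reopening of the product, which the electron-poor ligand, the neutral medium and room temperature should secure, and no reaction at the 1,1-dimethylallyl vinyl group, which is unactivated and neopentyl-hindered. The 5-acetate keeps the peri oxygen from forming an O,O-chelate that would tie up the rhodium, and the ring A substituents are remote from C2.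

**Step 6**
Reactants: 13 (2S)-2-[3,4-bis(methoxymethoxy)phenyl]-7-(methoxymethoxy)-6-(2-methylbut-3-en-2-yl)-4-oxo-2,3-dihydrochromen-5-yl acetate
Product: 14 (2S)-2-(3,4-dihydroxyphenyl)-5,7-dihydroxy-6-(2-methylbut-3-en-2-yl)-2,3-dihydrochromen-4-one
Conditions: HCl (1.25 M in MeOH), Ar, 0 → 40 °C, 6–12 h; work-up at pH 4–5
Reagents that add atoms: none
Why: Acid-catalysed transacetalisation and transesterification to methanol should remove the three aryl methoxymethyl ethers and the peri-acetate (activated by the neighbouring carbonyl) in one operation; the excess methanol intercepts the methoxymethyl cation before it can attack C8, a monosubstituted vinyl group on a quaternary carbon is not protonated by dilute HCl, and C2, which epimerises through base-induced ring opening, sees no base.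

**Compound list**
1 | 5,7-dihydroxychromen-4-one | O=c1ccoc2cc(O)cc(O)c12 | starting material
2 | 1-bromo-3-methylbut-2-ene (prenyl bromide) | CC(C)=CCBr | starting material
3 | 5-hydroxy-7-(methoxymethoxy)chromen-4-one (not isolated) | O=c1ccoc2cc(OCOC)cc(O)c12 | intermediate
4 | 7-(methoxymethoxy)-5-[(3-methylbut-2-en-1-yl)oxy]chromen-4-one | O=c1ccoc2cc(OCOC)cc(OCC=C(C)C)c12 | intermediate
5 | 7-(methoxymethoxy)-6-(2-methylbut-3-en-2-yl)-6H-chromene-4,5-dione (Claisen dienone, racemic, not isolated) | O=C1C=COC2=C1C(=O)C(C(C)(C)C=C)C(OCOC)=C2 | intermediate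
6 | 5-hydroxy-7-(methoxymethoxy)-6-(2-methylbut-3-en-2-yl)chromen-4-one (not isolated) | O=c1ccoc2cc(OCOC)c(C(C)(C)C=C)c(O)c12 | intermediate
7 | 7-(methoxymethoxy)-6-(2-methylbut-3-en-2-yl)-4-oxochromen-5-yl acetate | CC(=O)Oc1c(C(C)(C)C=C)c(OCOC)cc2occc(=O)c12 | intermediate
8 | 4-bromobenzene-1,2-diol | Oc1ccc(Br)cc1O | starting material
9 | 4-bromo-1,2-bis(methoxymethoxy)benzene | COCOc1ccc(Br)cc1OCOC | intermediate
10 | [3,4-bis(methoxymethoxy)phenyl]lithium (not isolated) | [Li]c1ccc(OCOC)c(OCOC)c1 | intermediate
11 | lithium [3,4-bis(methoxymethoxy)phenyl]tri(propan-2-yloxy)borate (not isolated) | [Li+].CC(C)O[B-](OC(C)C)(OC(C)C)c1ccc(OCOC)c(OCOC)c1 | intermediate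
12 | [3,4-bis(methoxymethoxy)phenyl]boronic acid | OB(O)c1ccc(OCOC)c(OCOC)c1 | intermediate
13 | (2S)-2-[3,4-bis(methoxymethoxy)phenyl]-7-(methoxymethoxy)-6-(2-methylbut-3-en-2-yl)-4-oxo-2,3-dihydrochromen-5-yl acetate | C=CC(C)(C)c1c(OCOC)cc2c(c1OC(C)=O)C(=O)C[C@@H](c1ccc(OCOC)c(OCOC)c1)O2 | intermediate
14 | (2S)-2-(3,4-dihydroxyphenyl)-5,7-dihydroxy-6-(2-methylbut-3-en-2-yl)-2,3-dihydrochromen-4-one | C=CC(C)(C)c1c(O)cc2c(c1O)C(=O)C[C@@H](c1ccc(O)c(O)c1)O2 | target

**Step count:** 6 steps in total; longest linear sequence 4 (steps 1, 2, 5, 6 or steps 3, 4, 5, 6).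

**Steps most likely to fail**

Step 2. The allyl group may shift onward from C6 to C8 (para migration through the dienone) faster than the dienone is trapped, or the allyl ether may be lost thermally. The C6–C bond would then be made by cross-coupling. Compound 3, isolated by leaving out the bromide in step 1, would be iodinated ortho to the free 5-OH with benzyltrimethylammonium dichloroiodate and CaCO3 in CH2Cl2/MeOH to give 5-hydroxy-6-iodo-7-(methoxymethoxy)chromen-4-one F1. A γ-selective Suzuki–Miyaura coupling of F1 with 3-methylbut-2-enylboronic acid pinacol ester (Pd(OAc)2, a bulky dialkylbiarylphosphine of the kind that favours the branched product, aqueous K3PO4, THF) would give phenol 6. Acetylation (Ac2O, Et3N, DMAP) would return to the route at 7.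

Step 5. Carbometalation may be slow on this electron-rich, hindered chromone, or the facial selectivity may be insufficient. Compounds 7 and 12 would then be joined without chiral ligand ([Rh(OH)(C8H12)]2 alone, dioxane/H2O, 40 °C) to racemic 2-[3,4-bis(methoxymethoxy)phenyl]-7-(methoxymethoxy)-6-(2-methylbut-3-en-2-yl)-4-oxo-2,3-dihydrochromen-5-yl acetate F2. F2 would be resolved kinetically by Noyori asymmetric transfer hydrogenation with the catalyst enantiomer that gives the (4R)-carbinol, expected to be RuCl(p-cymene)[(R,R)-TsNCH(Ph)CH(Ph)NH2] (HCO2H/Et3N, EtOAc, room temperature, stopped near half conversion). The (2R)-enantiomer should be reduced to the cis-(2R,4R)-flavan-4-ol F3 and separated, leaving the (2S)-ketone 13, where the route is rejoined.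

Step 6. The methoxymethyl cation may alkylate C8 of the freed phloroglucinol ring, acid may open ring C with erosion of C2, or the hindered 5-acetate may cleave slowly. The unmasking would then be split into two stages. ZnBr2/n-PrSH in CH2Cl2 at 0 °C (the thiol captures the methoxymethyl cation) would take 13 to (2S)-2-(3,4-dihydroxyphenyl)-7-hydroxy-6-(2-methylbut-3-en-2-yl)-4-oxo-2,3-dihydrochromen-5-yl acetate F4. NH4OAc in aqueous MeOH at room temperature would then remove the acetate under neutral conditions and give 14.

**Further compounds**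
F1 | step 2 | 5-hydroxy-6-iodo-7-(methoxymethoxy)chromen-4-one | O=c1ccoc2cc(OCOC)c(I)c(O)c12
F2 | step 5 | racemic 2-[3,4-bis(methoxymethoxy)phenyl]-7-(methoxymethoxy)-6-(2-methylbut-3-en-2-yl)-4-oxo-2,3-dihydrochromen-5-yl acetate | C=CC(C)(C)c1c(OCOC)cc2c(c1OC(C)=O)C(=O)CC(c1ccc(OCOC)c(OCOC)c1)O2
F3 | step 5 | (2R,4R)-2-[3,4-bis(methoxymethoxy)phenyl]-4-hydroxy-7-(methoxymethoxy)-6-(2-methylbut-3-en-2-yl)-3,4-dihydro-2H-chromen-5-yl acetate | C=CC(C)(C)c1c(OCOC)cc2c(c1OC(C)=O)[C@H](O)C[C@H](c1ccc(OCOC)c(OCOC)c1)O2
F4 | step 6 | (2S)-2-(3,4-dihydroxyphenyl)-7-hydroxy-6-(2-methylbut-3-en-2-yl)-4-oxo-2,3-dihydrochromen-5-yl acetate | C=CC(C)(C)c1c(O)cc2c(c1OC(C)=O)C(=O)C[C@@H](c1ccc(O)c(O)c1)O2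
A1 | direct plan | 1-[2,4,6-trihydroxy-3-(2-methylbut-3-en-2-yl)phenyl]ethanone | CC(=O)c1c(O)cc(O)c(C(C)(C)C=C)c1O
A2 | direct plan | 3,4-bis(tert-butyldimethylsilyloxy)benzaldehyde | O=Cc1ccc(O[Si](C)(C)C(C)(C)C)c(O[Si](C)(C)C(C)(C)C)c1
A3 | direct plan | (E)-3-[3,4-bis(tert-butyldimethylsilyloxy)phenyl]-1-[2,4,6-trihydroxy-3-(2-methylbut-3-en-2-yl)phenyl]prop-2-en-1-one | C=CC(C)(C)c1c(O)cc(O)c(C(=O)/C=C/c2ccc(O[Si](C)(C)C(C)(C)C)c(O[Si](C)(C)C(C)(C)C)c2)c1O
A4 | direct plan | (2S)-2-[3,4-bis(tert-butyldimethylsilyloxy)phenyl]-5,7-dihydroxy-6-(2-methylbut-3-en-2-yl)-2,3-dihydrochromen-4-one | C=CC(C)(C)c1c(O)cc2c(c1O)C(=O)C[C@@H](c1ccc(O[Si](C)(C)C(C)(C)C)c(O[Si](C)(C)C(C)(C)C)c1)O2
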